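Early in Saturday's run target climbs fast, to 21.0% at 2.08 d, and then it levels off: the readings from 6.00 d on average 28.4%, that is 12.5 mM, although partner was charged at 50 mM against 44 mM of substrate.

| flask | substrate | partner | remark | time |
|---|---|---|---|---|
| Thursday's | 20 mM | 50 mM | run made earlier |  |
| Monday's | 28 mM | 50 mM | run made earlier |  |
| Saturday's | 44 mM | 50 mM | run made earlier |  |
| east | 20 mM | 50.0 mM | a single well-mixed tank run continuously and read at steady state, 20 d in it on average |  |
| south-west | 20 mM | 50.0 mM | everything together in a closed stirred flask, run for 20 d | 20 d |
| north | 20 mM | 50.0 mM | one stirred flow tank at steady state, fed with the mixture as stated, mean residence time 60.0 d |  |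
| north-west | 20 mM | 50.0 mM (fed, over 16.0 d) | a stirred flask in which partner is dosed at a steady rate over 16.0 d without added volume, worked up at 20 d | 20 d |

- Thursday's (time / d: target / %, side product A / %, side product B / %): 2.08: 51.7, 1.4, 1.6; 4.00: 69.6, 1.0, 0; 6.00: 79.1, 1.4, 0.7; 8.00: 82.1, 3.4, 0; 10.0: 88.5, 2.4, 1.0; 12.0: 89.6, 3.2, 0
- Monday's (time / d: target / %, side product A / %, side product B / %): 0.833: 20.6, 0.7, 1.0; 2.50: 42.8, 0.2, 0; 4.00: 54.1, 0, 2.1; 6.00: 62.6, 1.5, 1.1; 10.0: 71.0, 3.4, 1.1; 12.0: 73.5, 3.8, 0
- Saturday's (time / d: target / %, side product A / %, side product B / %): 2.08: 21.0, 0, 2.6; 4.00: 24.7, 0, 1.1; 6.00: 27.6, 2.4, 2.2; 8.00: 27.1, 1.4, 2.3; 10.0: 30.8, 4.4, 2.0; 12.0: 28.2, 4.0, 1.9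

(scatter of a reading: 1 percentage point)

- in percentages every species weighs as the substrate in it: one side product B counts as two
- the stated concentrations are those of everything mixed, before any reaction; amounts are the same in each set-up
- the feed brings no volume worth counting
- the earlier runs were made in a closed, stirred flask

- the set-up with the highest share of target in all that became target or side product A or side product B, at the outlet or at the end ("none" if the first two lie within 2 percentage points) (east / south-west / north / north-west / none)
- share of target in all that became target or side product A or side product B, at the outlet or at the end, east
- share of target in all that became target or side product A or side product B, at the outlet or at the end, south-west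
- share of target in all that became target or side product A or side product B, at the outlet or at the end, north
- share of target in all that became target or side product A or side product B, at the outlet or at the end, north-west

Those numbers fit if each target takes two partners, one capturing substrate and one finishing the product. Saturday then called for 88.0 mM, which makes partner the limiting reagent there. If capture runs ahead of finishing, the partner remaining after capture becomes target, so 12.5 mM remaining means 37.5 mM captured, and 6.51 mM of substrate leaked away without partner.

Take the leak as first order in substrate and capture as first order in substrate and in [partner]. Leak then stands to capture as K to [partner], and summing while [partner] falls makes the leak K times the logarithm of charge over remainder. Saturday's leak divided by the logarithm of 4.00 gives K = 4.70 mM, the [partner] at which leak and capture take substrate equally, a selectivity factor in concentration units.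

By this reckoning, south-west leaks 2.04 mM and captures 89.8% of its substrate. North-west starts without partner, and its dose of 3.12 mM d⁻¹ cannot bring [partner] to K before 1.50 d, so the leak outruns capture for that stretch. The readings time neither route, so this gives a direction and no number.

The forecast said none, with east 92.8% (90% to 95%), south-west 93.2% (90.5% to 95.5%), north 82.7% (76% to 87%) and north-west 75% (60% to 91%), on the ground: “Dosing partner starves the reaction while substrate kills activity”.

The simulation gives south-west as best, with east 90.0%, south-west 93.6%, north 85.5% and north-west 32.6%. North-west stands 42 percentage points below the forecast.

    intermediate C ⇌ intermediate D (K = 16.0, k = 0.00377 h⁻¹)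
    substrate → intermediate A (k = 0.0257 h⁻¹)
    substrate + partner → intermediate B (k = 6.73 L mol⁻¹ h⁻¹)
    intermediate D → side product A (k = 0.00671 h⁻¹)
    partner + intermediate B → target (k = 0.665 L mol⁻¹ h⁻¹)
    substrate + intermediate A → side product B (k = 1.51 L mol⁻¹ h⁻¹)
    intermediate A → intermediate C (k = 0.114 h⁻¹)

In north-west substrate has a half-life of 1.1 d by the path to intermediate A alone, shorter than the 1.50 d before which the dose cannot bring K, and target ends at 25.3% at 20.0 d. The neighbour of north-west, dosed with 120 mM of partner over the same 16.0 d, cannot bring K before 0.626 d, a bound earlier than north-west's. Both times count the dose with no uptake by capture, so they are lower bounds. Its target ends at 40.0%, more than in north-west, and its asked share at 48.6%.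

The runs were generated by integration from invented constants; scatter was added.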